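**Plan**
Retrosynthesis: O5 is masked as a methyl ether and the two ring B phenols as benzyl ethers; C4–C4a and C2–C3 are then cut together, leaving an O-aryl oxocarbenium ion (the cationic 2-oxadiene C4a=C8a–O1=C2) and methoxyketene as its dimethyl acetal; the cation goes back through acylal 7 to benzyl aryl ether 6, which is cut at O1–C2, and ring B is cut at its formyl carbon.
Forward: ring B is built from methoxyhydroquinone (benzylation, formylation, reduction), joined to 3,4,5-trimethoxyphenol through O1–C2, C2 is raised to the acetal level, ring C is closed last between the two finished arenes, and one Lewis acid step frees the three phenols.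
Enabling features: C2 is benzylic to the 2,4,5-trioxygenated ring B (O2′ ortho, O4′ para) and bonded to O1, so it ionises readily; ring A is a symmetric 3,4,5-trimethoxyphenoxy unit with two equivalent, strongly nucleophilic ortho carbons, so C4a needs no directing group and O5 is freed later by carbonyl-assisted demethylation; C3–C4 is a methoxyketene unit (C3 nucleophilic, C4 at the acid level).
Stereochemistry: C2 is set in the key step by a chiral hydrogen-bond-donor catalyst paired with the oxocarbenium triflate; C3 follows by equilibration to the trans (2R,3R) isomer.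
Key step: step 7

Assumption: the antipode of the squaramide catalyst that leaves the Si face of the oxocarbenium carbon open (Si-face attack gives 2R) is used; which antipode this is must be fixed in a pilot run.

**Step 1**
Reactants: 1 2-methoxybenzene-1,4-diol
Product: 2 1,4-bis(benzyloxy)-2-methoxybenzene
Conditions: BnBr (2.3 equiv), K2CO3, DMF, 60 °C, under N2
Reagents that add atoms: benzyl bromide, BrCc1ccccc1
Why: Williamson ether synthesis on both phenols, run without air so that the hydroquinone is not oxidised to the quinone.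

**Step 2**
Reactants: 2 1,4-bis(benzyloxy)-2-methoxybenzene
Product: 3 2,5-bis(benzyloxy)-4-methoxybenzaldehyde
Conditions: POCl3, DMF, 0 → 70 °C; then ice/H2O
Reagents that add atoms: N,N-dimethylformamide, CN(C)C=O; water, O
Why: Vilsmeier–Haack formylation should go to the only unhindered carbon that is para to one oxygen (OMe) and ortho to another (OBn), as with 1,2,4-trimethoxybenzene.

**Step 3**
Reactants: 3 2,5-bis(benzyloxy)-4-methoxybenzaldehyde
Product: 4 [2,5-bis(benzyloxy)-4-methoxyphenyl]methanol
Conditions: NaBH4, MeOH/THF, 0 °C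
Reagents that add atoms: none
Why: Borohydride reduction of an aryl aldehyde leaves aryl ethers untouched.

**Step 4**
Reactants: 4 [2,5-bis(benzyloxy)-4-methoxyphenyl]methanol; 5 3,4,5-trimethoxyphenol
Product: 6 1,4-bis(benzyloxy)-2-methoxy-5-[(3,4,5-trimethoxyphenoxy)methyl]benzene
Conditions: PPh3, DIAD, THF, 0 °C → rt
Reagents that add atoms: none
Why: Mitsunobu etherification of a primary benzylic alcohol with a phenol forms the O1–C2 bond and avoids isolating the labile electron-rich benzyl halide.

**Step 5**
Reactants: 6 1,4-bis(benzyloxy)-2-methoxy-5-[(3,4,5-trimethoxyphenoxy)methyl]benzene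
Product: 7 rac-[2,5-bis(benzyloxy)-4-methoxyphenyl](3,4,5-trimethoxyphenoxy)methyl 2,2-dimethylpropanoate
Conditions: DDQ (1.1 equiv), PivOH (5 equiv), 4 Å MS, CH2Cl2, 0 °C; filtration through basic alumina, used crude
Reagents that add atoms: pivalic acid, CC(C)(C)C(=O)O
Why: DDQ oxidation of an electron-rich benzylic ether (hydride abstraction at C2 of the 2,4,5-trialkoxybenzyl group) with capture of the cation by the carboxylic acid should give the acylal, whose stereocentre is erased again on ionisation.

**Step 6**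
Reactants: 8 1,1,2,2-tetramethoxyethane
Product: 9 1,1,2-trimethoxyethene
Conditions: TMSOTf (1.05 equiv), iPr2NEt (1.3 equiv), CH2Cl2, −20 °C → rt; distilled and used fresh
Reagents that add atoms: none
Why: Silyl triflate/amine elimination of methanol from a dimethyl acetal (ionisation of one acetal, deprotonation at the neighbouring carbon) should give the ketene acetal.

**Step 7**
Reactants: 7 rac-[2,5-bis(benzyloxy)-4-methoxyphenyl](3,4,5-trimethoxyphenoxy)methyl 2,2-dimethylpropanoate; 9 1,1,2-trimethoxyethene
Product: 13 (2R,3R)-2-[2,5-bis(benzyloxy)-4-methoxyphenyl]-3,5,6,7-tetramethoxy-2,3-dihydro-4H-chromen-4-one, via oxocarbenium triflate 10 (not isolated), via dimethoxycarbenium triflate 11 (not isolated), via chromanone dimethyl ketal 12 (not isolated)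
Conditions: chiral squaramide hydrogen-bond donor (aryl-pyrrolidine tert-leucine amide type, 10 mol %), TESOTf (1.2 equiv), 2,6-di-tert-butyl-4-methylpyridine (1.5 equiv), 9 (2.5 equiv), MTBE, −78 → −40 °C; then 5% aq. citric acid, THF, 0 °C; then Et3N (0.2 equiv), CH2Cl2, rt
Reagents that add atoms: water, O
Why: Proposed new method: the squaramide-bound silyl triflate removes the pivalate of 7 as silyl ester, so that only the O-aryl oxocarbenium ion 10 can form; the nucleophilic C3 of ketene acetal 9 adds to C2 to give the dimethoxycarbenium ion 11, whose cationic C4 is attacked by the ortho carbon of ring A to give ketal 12, and mild acid hydrolyses 12 to ketone 13. The closest known reaction types are the oxa-Povarov reaction (aryl oxocarbenium ion plus alkene to chromans by stepwise addition and Friedel–Crafts closure) and the squaramide/silyl triflate-catalysed enantioselective Mukaiyama addition to oxocarbenium ions from aryl acetals; new are the ketene acetal as two-carbon partner, which brings C4 in at the ketone level, and an O-aryl oxocarbenium ion in the chiral ion pair. C2–C3 forms first in an open intermolecular transition state, and ring C then closes in a 6-exo-trig Friedel–Crafts mode (C4a attacks the cationic C4, whose C=O+ bond lies outside the forming ring). C2 is set by the catalyst, whose bound triflate and arene (cation–π contact with the flat ArB–CH=O+–ArA ion) should leave the Si face open and so give 2R; C3 is set afterwards under thermodynamic control, since hydrolysis and the amine treatment equilibrate it through the enol to the trans diequatorial isomer without breaking a bond at C2. The step needs ionisation toward the aryl oxocarbenium ion (secured by the carboxylate leaving group), a single site of ring closure (secured by the equivalence of the two ortho carbons of ring A) and closure faster than methyl loss from 11 (favoured by the weakly nucleophilic bound triflate and the six-membered intramolecular path).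

**Step 8**
Reactants: 13 (2R,3R)-2-[2,5-bis(benzyloxy)-4-methoxyphenyl]-3,5,6,7-tetramethoxy-2,3-dihydro-4H-chromen-4-one
Product: 14 (2R,3R)-2-(2,5-dihydroxy-4-methoxyphenyl)-5-hydroxy-3,6,7-trimethoxy-2,3-dihydro-4H-chromen-4-one
Conditions: BCl3 (5 equiv), C6HMe5 (6 equiv), CH2Cl2, −78 → 0 °C; then MeOH, aq. NaHCO3
Reagents that add atoms: none
Why: BCl3 with pentamethylbenzene as benzyl cation scavenger cleaves aryl benzyl ethers at low temperature, and the same reagent chelated to the C4 carbonyl should cleave only the peri 5-methyl ether, leaving the 3-, 6-, 7- and 4′-methyl ethers and both stereocentres.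

**Compound list**
1 | 2-methoxybenzene-1,4-diol | COc1cc(O)ccc1O | starting material
2 | 1,4-bis(benzyloxy)-2-methoxybenzene | COc1cc(OCc2ccccc2)ccc1OCc1ccccc1 | intermediate
3 | 2,5-bis(benzyloxy)-4-methoxybenzaldehyde | COc1cc(OCc2ccccc2)c(C=O)cc1OCc1ccccc1 | intermediate
4 | [2,5-bis(benzyloxy)-4-methoxyphenyl]methanol | COc1cc(OCc2ccccc2)c(CO)cc1OCc1ccccc1 | intermediate
5 | 3,4,5-trimethoxyphenol | COc1cc(O)cc(OC)c1OC | starting material
6 | 1,4-bis(benzyloxy)-2-methoxy-5-[(3,4,5-trimethoxyphenoxy)methyl]benzene | COc1cc(OCc2ccccc2)c(COc2cc(OC)c(OC)c(OC)c2)cc1OCc1ccccc1 | intermediate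
7 | rac-[2,5-bis(benzyloxy)-4-methoxyphenyl](3,4,5-trimethoxyphenoxy)methyl 2,2-dimethylpropanoate | COc1cc(OCc2ccccc2)c(C(OC(=O)C(C)(C)C)Oc2cc(OC)c(OC)c(OC)c2)cc1OCc1ccccc1 | intermediate
8 | 1,1,2,2-tetramethoxyethane | COC(OC)C(OC)OC | starting material
9 | 1,1,2-trimethoxyethene | COC=C(OC)OC | intermediate
10 | {[2,5-bis(benzyloxy)-4-methoxyphenyl]methylidene}(3,4,5-trimethoxyphenyl)oxonium trifluoromethanesulfonate | COc1cc(OCc2ccccc2)c(C=[O+]c2cc(OC)c(OC)c(OC)c2)cc1OCc1ccccc1.[O-]S(=O)(=O)C(F)(F)F | intermediate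
11 | [(3R)-3-[2,5-bis(benzyloxy)-4-methoxyphenyl]-1,2-dimethoxy-3-(3,4,5-trimethoxyphenoxy)propylidene](methyl)oxonium trifluoromethanesulfonate (methoxy-bearing carbon unassigned) | COc1cc(OCc2ccccc2)c([C@@H](Oc2cc(OC)c(OC)c(OC)c2)C(OC)C(OC)=[O+]C)cc1OCc1ccccc1.[O-]S(=O)(=O)C(F)(F)F | intermediate
12 | (2R)-2-[2,5-bis(benzyloxy)-4-methoxyphenyl]-3,4,4,5,6,7-hexamethoxy-3,4-dihydro-2H-chromene (C3 unassigned) | COc1cc(OCc4ccccc4)c([C@H]2Oc3cc(OC)c(OC)c(OC)c3C(OC)(OC)C2OC)cc1OCc1ccccc1 | intermediate
13 | (2R,3R)-2-[2,5-bis(benzyloxy)-4-methoxyphenyl]-3,5,6,7-tetramethoxy-2,3-dihydro-4H-chromen-4-one | COc1cc(OCc4ccccc4)c([C@H]2Oc3cc(OC)c(OC)c(OC)c3C(=O)[C@@H]2OC)cc1OCc1ccccc1 | intermediate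
14 | (2R,3R)-2-(2,5-dihydroxy-4-methoxyphenyl)-5-hydroxy-3,6,7-trimethoxy-2,3-dihydro-4H-chromen-4-one | COc1cc(O)c([C@H]2Oc3cc(OC)c(OC)c(O)c3C(=O)[C@@H]2OC)cc1O | target

**Step count**
Total: 8 steps. Longest linear sequence: 7 steps (steps 1 to 5, 7 and 8, from compound 1).

**Steps most likely to fail**

1. Step 7 (proposed new method). The dimethoxycarbenium ion may lose a methyl group to give the open-chain methyl ester before it closes onto ring A. Facial selectivity at C2 in the ion pair may be poor. The ketene acetal may be consumed by self-condensation. Fallback, known chemistry, setting out from 5 and 3 and coming back at 13: ortho-acetylation of 5 (BF3·OEt2, AcOH) should give 1-(6-hydroxy-2,3,4-trimethoxyphenyl)ethanone F1. Protection with MOMCl/iPr2NEt gives 1-[6-(methoxymethoxy)-2,3,4-trimethoxyphenyl]ethanone F2. Claisen–Schmidt condensation with aldehyde 3 (KOH, EtOH) gives (2E)-3-[2,5-bis(benzyloxy)-4-methoxyphenyl]-1-[6-(methoxymethoxy)-2,3,4-trimethoxyphenyl]prop-2-en-1-one F3. Juliá–Colonna epoxidation (poly-L-leucine, urea–H2O2, DBU, THF) gives [(2R,3S)-3-[2,5-bis(benzyloxy)-4-methoxyphenyl]oxiran-2-yl][6-(methoxymethoxy)-2,3,4-trimethoxyphenyl]methanone F4. HCl in MeOH/THF removes the MOM group, and the freed phenol opens the epoxide at the benzylic carbon (6-endo, inversion) to (2R,3R)-2-[2,5-bis(benzyloxy)-4-methoxyphenyl]-3-hydroxy-5,6,7-trimethoxy-2,3-dihydro-4H-chromen-4-one F5. Methylation of O3 with MeI/Ag2O gives 13.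

2. Step 5. The acylal may ionise and hydrolyse during isolation, the hydroquinone anion of the oxidant may compete with pivalate for the cation, and a second oxidation at C2 is possible. Fallback, setting out from 3 and coming back at 10: Pinnick oxidation (NaClO2, NaH2PO4, 2-methyl-2-butene) gives 2,5-bis(benzyloxy)-4-methoxybenzoic acid F6. Steglich esterification with 5 (EDC, DMAP) gives 3,4,5-trimethoxyphenyl 2,5-bis(benzyloxy)-4-methoxybenzoate F7. Reduction with iBu2AlH at −78 °C and trapping of the aluminium hemiacetal with Ac2O/pyridine/DMAP gives rac-[2,5-bis(benzyloxy)-4-methoxyphenyl](3,4,5-trimethoxyphenoxy)methyl acetate F8. F8 takes the place of 7 in step 7 and ionises to the same oxocarbenium triflate 10.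

3. Step 8. The Lewis acid may ionise the benzylic C2–O1 bond (ring opening, loss of configuration at C2), and demethylation may run on to O6 or O4′. Fallback, setting out from 13 and coming back at 14: chelation-controlled demethylation of the peri ether only with MgI2 (diethyl etherate, toluene/THF) gives (2R,3R)-2-[2,5-bis(benzyloxy)-4-methoxyphenyl]-5-hydroxy-3,6,7-trimethoxy-2,3-dihydro-4H-chromen-4-one F9. Neutral hydrogenolysis of the two benzyl ethers (H2, Pd(OH)2/C, EtOAc) gives 14.

**Further compounds**
F1 | step 7 | 1-(6-hydroxy-2,3,4-trimethoxyphenyl)ethanone | CC(=O)c1c(O)cc(OC)c(OC)c1OC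
F2 | step 7 | 1-[6-(methoxymethoxy)-2,3,4-trimethoxyphenyl]ethanone | CC(=O)c1c(OCOC)cc(OC)c(OC)c1OC
F3 | step 7 | (2E)-3-[2,5-bis(benzyloxy)-4-methoxyphenyl]-1-[6-(methoxymethoxy)-2,3,4-trimethoxyphenyl]prop-2-en-1-one | COCOc1cc(OC)c(OC)c(OC)c1C(=O)/C=C/c1cc(OCc2ccccc2)c(OC)cc1OCc1ccccc1
F4 | step 7 | [(2R,3S)-3-[2,5-bis(benzyloxy)-4-methoxyphenyl]oxiran-2-yl][6-(methoxymethoxy)-2,3,4-trimethoxyphenyl]methanone | COCOc1cc(OC)c(OC)c(OC)c1C(=O)[C@@H]1O[C@H]1c1cc(OCc2ccccc2)c(OC)cc1OCc1ccccc1
F5 | step 7 | (2R,3R)-2-[2,5-bis(benzyloxy)-4-methoxyphenyl]-3-hydroxy-5,6,7-trimethoxy-2,3-dihydro-4H-chromen-4-one | COc1cc(OCc4ccccc4)c([C@H]2Oc3cc(OC)c(OC)c(OC)c3C(=O)[C@@H]2O)cc1OCc1ccccc1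
F6 | step 5 | 2,5-bis(benzyloxy)-4-methoxybenzoic acid | COc1cc(OCc2ccccc2)c(C(=O)O)cc1OCc1ccccc1
F7 | step 5 | 3,4,5-trimethoxyphenyl 2,5-bis(benzyloxy)-4-methoxybenzoate | COc1cc(OCc2ccccc2)c(C(=O)Oc2cc(OC)c(OC)c(OC)c2)cc1OCc1ccccc1
F8 | step 5 | rac-[2,5-bis(benzyloxy)-4-methoxyphenyl](3,4,5-trimethoxyphenoxy)methyl acetate | COc1cc(OCc2ccccc2)c(C(OC(C)=O)Oc2cc(OC)c(OC)c(OC)c2)cc1OCc1ccccc1
F9 | step 8 | (2R,3R)-2-[2,5-bis(benzyloxy)-4-methoxyphenyl]-5-hydroxy-3,6,7-trimethoxy-2,3-dihydro-4H-chromen-4-one | COc1cc(OCc4ccccc4)c([C@H]2Oc3cc(OC)c(OC)c(O)c3C(=O)[C@@H]2OC)cc1OCc1ccccc1
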